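**Retrosynthetic overview**

1. The target, (2S,4R,6S) with all three ring substituents cis, comes from NaBH4 reduction of the C4 ketone, which comes from cis-hydrogenation (with loss of three benzyl groups) of a 6-aryl-2-alkyl-2,3-dihydro-4H-pyran-4-one; C2 and C4 are both relayed from C6.
2. Key disconnection: the aryl–C2 bond, made by 1,2-addition of 3,4-bis(benzyloxy)-5-methoxyphenyllithium to the lactone carbonyl of an (S)-4-methoxy-5,6-dihydro-2H-pyran-2-one, followed in the same flask by acid-induced 1,3-carbonyl transposition from C2 to C4.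
3. Enabling feature: in the tetrahydropyran ring, C2 carries both the ring oxygen O1 and the aryl carbon, and C4 (1,3 to C2) carries the hydroxyl. O1–C2–C3–C4–O is therefore a latent vinylogous carbonate: C2 can be an electrophilic lactone carbonyl, and the C4 oxygen needs no protecting group.
4. Ring order: the pyran is the only ring made. It is formed first, by a Ti–BINOL-catalysed hetero-Diels–Alder reaction of Brassard's diene with 3-[4-(benzyloxy)-3-methoxyphenyl]propanal, which sets C6 by catalysis, and is then carried through (lactone, dihydropyranone, tetrahydropyranone, tetrahydropyranol).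
5. The aryl donor comes from 5-bromo-2-hydroxy-3-methoxybenzaldehyde by Dakin oxidation and benzylation, so the bromine marks the carbon para to the central phenol oxygen.

Key step: step 7

Remark: ring atoms are numbered as in the target throughout (O1, aryl-bearing C2, carbinol C4, arylethyl-bearing C6), and the sense of induction of the Ti–BINOL catalyst in step 4 is assumed to follow the parent 3-phenylpropanal case (otherwise the antipodal ligand is used).

**Route**

Step 1
Reactants: 1 4-(3-hydroxypropyl)-2-methoxyphenol (dihydroconiferyl alcohol)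
Product: 2 3-[4-(benzyloxy)-3-methoxyphenyl]propan-1-ol
Conditions: BnBr, K2CO3, acetone, reflux
Reagents that add atoms: benzyl bromide, BrCc1ccccc1
Why: Williamson etherification with a carbonate base should alkylate only the phenol, which is far more acidic than the primary alcohol.

Step 2
Reactants: 2 3-[4-(benzyloxy)-3-methoxyphenyl]propan-1-ol
Product: 3 3-[4-(benzyloxy)-3-methoxyphenyl]propanal
Conditions: TEMPO (cat.), PhI(OAc)2, CH2Cl2, rt
Reagents that add atoms: none
Why: The TEMPO/(diacetoxyiodo)benzene oxidation of a primary alcohol should stop cleanly at the aldehyde and tolerates the electron-rich benzyl aryl ether.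

Step 3
Reactants: 4 methyl (E)-3-methoxybut-2-enoate
Product: 6 1,3-dimethoxy-1-(trimethylsilyloxy)buta-1,3-diene (Brassard's diene), via lithium dienolate 5 (not isolated)
Conditions: LDA, THF, −78 °C; then TMSCl, −78 °C → rt; filtration, distillation
Reagents that add atoms: chlorotrimethylsilane, C[Si](C)(C)Cl
Why: Kinetic γ-deprotonation of the vinylogous ester and O-silylation of the extended enolate is the standard silyl ketene acetal preparation of this diene.

Step 4
Reactants: 3 3-[4-(benzyloxy)-3-methoxyphenyl]propanal; 6 Brassard's diene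
Product: 8 (6S)-6-{2-[4-(benzyloxy)-3-methoxyphenyl]ethyl}-4-methoxy-5,6-dihydro-2H-pyran-2-one, via hydroxy enoate 7 (not isolated)
Conditions: Ti(OiPr)4 (10 mol %), (R)-BINOL (20 mol %), 4 Å MS, THF, −20 °C; then TFA, CH2Cl2, 0 °C
Reagents that add atoms: none
Why: The Ti–BINOL-catalysed formal hetero-Diels–Alder reaction of Brassard's diene (vinylogous Mukaiyama aldol, then acid-induced desilylation and lactonisation) should give the kavalactone-type lactone directly, the chiral Lewis acid choosing the aldehyde face and so setting C6 as S, as is precedented for 3-phenylpropanal.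

Step 5
Reactants: 9 5-bromo-2-hydroxy-3-methoxybenzaldehyde
Product: 11 5-bromo-3-methoxybenzene-1,2-diol, via aryl formate 10 (not isolated)
Conditions: 30 % H2O2, NaOH, H2O–THF, 0 °C → rt, N2; then aq. HCl
Reagents that add atoms: hydrogen peroxide, OO
Why: Dakin oxidation of an ortho-hydroxybenzaldehyde (hydroperoxide addition, aryl migration to the formate, hydrolysis in situ) should replace the formyl group by hydroxyl without touching the bromide.

Step 6
Reactants: 11 5-bromo-3-methoxybenzene-1,2-diol
Product: 12 1,2-bis(benzyloxy)-5-bromo-3-methoxybenzene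
Conditions: BnBr, K2CO3, DMF, 60 °C
Reagents that add atoms: benzyl bromide, BrCc1ccccc1
Why: Double Williamson etherification should protect both catechol hydroxyls as benzyl ethers, which survive aryllithium chemistry and are later removed in the hydrogenation step.

Step 7
Reactants: 12 1,2-bis(benzyloxy)-5-bromo-3-methoxybenzene; 8 (6S)-6-{2-[4-(benzyloxy)-3-methoxyphenyl]ethyl}-4-methoxy-5,6-dihydro-2H-pyran-2-one
Product: 15 (2S)-6-[3,4-bis(benzyloxy)-5-methoxyphenyl]-2-{2-[4-(benzyloxy)-3-methoxyphenyl]ethyl}-2,3-dihydro-4H-pyran-4-one, via aryllithium 13 (not isolated), via lithium lactolate 14 (not isolated)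
Conditions: n-BuLi, THF, −78 °C; then 8, THF, −78 °C; then 2 M HCl, THF, 0 °C → rt
Reagents that add atoms: water, O
Why: Br/Li exchange gives aryllithium 13, which adds 1,2 to the lactone carbonyl of the vinylogous carbonate 8 to give lithium lactolate 14, a tetrahedral intermediate that should persist at −78 °C and, even if it opened, would only unmask a deactivated β-methoxy enone, so a second addition is not expected. Aqueous HCl then ionises the lactol to a 2-aryl-4-methoxy-dihydropyrylium (vinylogous oxocarbenium) ion, water adds at C4 and methanol leaves, so the carbonyl moves from C2 to C4 and the new aryl–C2 bond ends on the enol-ether carbon of a 2,3-dihydro-4H-pyran-4-one. The closest known reaction type is the Stork–Danheiser 1,2-addition/1,3-carbonyl transposition of vinylogous esters, together with the hydride-addition/acid conversion of 4-alkoxy-5,6-dihydropyran-2-ones into dihydropyranones and the acid cyclodehydration of δ-hydroxy-1,3-diketones. No new ring is closed, since the pyran ring of 8 is carried through; should 14 open to its δ-hydroxy enone tautomer, it recloses by 6-exo-trig attack of the C6 hydroxyl on the aryl ketone followed by dehydration, the four-membered alternative being excluded. No new stereocentre is created, and the catalysis-derived C6 centre is a spectator because neither its C–O nor its C–H bond is touched. The step needs 1,2-addition in preference to conjugate addition–elimination at C4 and to γ-deprotonation at C5, which the hard and only moderately basic aryllithium, the donor-deactivated C4 and the low temperature should secure.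

Step 8
Reactants: 15 (2S)-6-[3,4-bis(benzyloxy)-5-methoxyphenyl]-2-{2-[4-(benzyloxy)-3-methoxyphenyl]ethyl}-2,3-dihydro-4H-pyran-4-one
Product: 16 (2S,6S)-2-(3,4-dihydroxy-5-methoxyphenyl)-6-[2-(4-hydroxy-3-methoxyphenyl)ethyl]tetrahydro-4H-pyran-4-one
Conditions: H2 (1 atm), 10 % Pd/C, EtOAc–MeOH, rt
Reagents that add atoms: none
Why: Heterogeneous syn-hydrogenation of the vinylogous ester C=C should deliver hydrogen to the ring face opposite the C6 side chain, which places the C2 aryl group cis to it (substrate control from C6, new centre 2S), while the same catalyst removes the three benzyl ethers by hydrogenolysis.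

Step 9
Reactants: 16 (2S,6S)-2-(3,4-dihydroxy-5-methoxyphenyl)-6-[2-(4-hydroxy-3-methoxyphenyl)ethyl]tetrahydro-4H-pyran-4-one
Product: 17 (2S,4R,6S)-2-(3,4-dihydroxy-5-methoxyphenyl)-6-[2-(4-hydroxy-3-methoxyphenyl)ethyl]tetrahydro-2H-pyran-4-ol
Conditions: NaBH4, MeOH–THF, −20 → 0 °C; aq. NH4Cl
Reagents that add atoms: none
Why: In this sodium borohydride reduction the small hydride should attack the chair tetrahydropyran-4-one (C2 and C6 substituents both equatorial) along the axial trajectory, giving the equatorial 4R alcohol cis to both substituents by substrate control.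

**Compound list**

1 | 4-(3-hydroxypropyl)-2-methoxyphenol | COc1cc(CCCO)ccc1O | starting material
2 | 3-[4-(benzyloxy)-3-methoxyphenyl]propan-1-ol | COc1cc(CCCO)ccc1OCc1ccccc1 | intermediate
3 | 3-[4-(benzyloxy)-3-methoxyphenyl]propanal | COc1cc(CCC=O)ccc1OCc1ccccc1 | intermediate
4 | methyl (E)-3-methoxybut-2-enoate | CO/C(C)=C/C(=O)OC | starting material
5 | lithium 1,3-dimethoxybuta-1,3-dien-1-olate (geometry at C1=C2 not defined; not isolated) | C=C(OC)C=C(OC)O[Li] | intermediate
6 | 1,3-dimethoxy-1-(trimethylsilyloxy)buta-1,3-diene, Brassard's diene (geometry at C1=C2 as formed, without consequence) | C=C(OC)C=C(OC)O[Si](C)(C)C | intermediate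
7 | methyl (2E,5S)-7-[4-(benzyloxy)-3-methoxyphenyl]-5-hydroxy-3-methoxyhept-2-enoate (not isolated) | COc1cc(CC[C@H](O)C/C(OC)=C\C(=O)OC)ccc1OCc1ccccc1 | intermediate
8 | (6S)-6-{2-[4-(benzyloxy)-3-methoxyphenyl]ethyl}-4-methoxy-5,6-dihydro-2H-pyran-2-one | COc1cc(CC[C@H]2CC(OC)=CC(=O)O2)ccc1OCc1ccccc1 | intermediate
9 | 5-bromo-2-hydroxy-3-methoxybenzaldehyde | COc1cc(Br)cc(C=O)c1O | starting material
10 | 5-bromo-2-hydroxy-3-methoxyphenyl formate (not isolated) | COc1cc(Br)cc(OC=O)c1O | intermediate
11 | 5-bromo-3-methoxybenzene-1,2-diol | COc1cc(Br)cc(O)c1O | intermediate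
12 | 1,2-bis(benzyloxy)-5-bromo-3-methoxybenzene | COc1cc(Br)cc(OCc2ccccc2)c1OCc1ccccc1 | intermediate
13 | [3,4-bis(benzyloxy)-5-methoxyphenyl]lithium (not isolated) | COc1cc([Li])cc(OCc2ccccc2)c1OCc1ccccc1 | intermediate
14 | lithium (6S)-2-[3,4-bis(benzyloxy)-5-methoxyphenyl]-6-{2-[4-(benzyloxy)-3-methoxyphenyl]ethyl}-4-methoxy-5,6-dihydro-2H-pyran-2-olate (C2 epimers; not isolated) | COc1cc(CC[C@H]2CC(OC)=CC(O[Li])(c3cc(OCc4ccccc4)c(OCc4ccccc4)c(OC)c3)O2)ccc1OCc1ccccc1 | intermediate
15 | (2S)-6-[3,4-bis(benzyloxy)-5-methoxyphenyl]-2-{2-[4-(benzyloxy)-3-methoxyphenyl]ethyl}-2,3-dihydro-4H-pyran-4-one | COc1cc(CC[C@H]2CC(=O)C=C(c3cc(OCc4ccccc4)c(OCc4ccccc4)c(OC)c3)O2)ccc1OCc1ccccc1 | intermediate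
16 | (2S,6S)-2-(3,4-dihydroxy-5-methoxyphenyl)-6-[2-(4-hydroxy-3-methoxyphenyl)ethyl]tetrahydro-4H-pyran-4-one (2,6-cis) | COc1cc(CC[C@H]2CC(=O)C[C@@H](c3cc(O)c(O)c(OC)c3)O2)ccc1O | intermediate
17 | (2S,4R,6S)-2-(3,4-dihydroxy-5-methoxyphenyl)-6-[2-(4-hydroxy-3-methoxyphenyl)ethyl]tetrahydro-2H-pyran-4-ol (all-cis) | COc1cc(CC[C@H]2C[C@@H](O)C[C@@H](c3cc(O)c(O)c(OC)c3)O2)ccc1O | target

**Step count and risks**

Total step count: 9. Longest linear sequence: 6 steps (steps 1, 2, 4, 7, 8, 9).

Steps most likely to fail: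

Step 7. The aryllithium may act as a base at C5 (γ-deprotonation followed by β-elimination of the lactone carboxylate, which opens the ring and destroys C6), or a second aryl group may add after ring opening. The fallback sets out from 8 and returns at 15, still forming the same aryl–C2 bond but on an open-chain acyl donor. Lactone 8 would be opened with MeNH(OMe)·HCl/AlMe3 (CH2Cl2, 0 °C → rt) to (2E,5S)-7-[4-(benzyloxy)-3-methoxyphenyl]-5-hydroxy-N,3-dimethoxy-N-methylhept-2-enamide F1. Silylation (TBSCl, imidazole, DMF) would give the 5-O-TBS Weinreb amide F2. Addition of aryllithium 13 (from 12, n-BuLi, THF, −78 °C) should stop at the chelated tetrahedral stage and give, on work-up, the aryl β-methoxy enone (2E,5S)-1-[3,4-bis(benzyloxy)-5-methoxyphenyl]-7-[4-(benzyloxy)-3-methoxyphenyl]-5-[(tert-butyldimethylsilyl)oxy]-3-methoxyhept-2-en-1-one F3. Treatment with 2 M HCl in THF would then remove the silyl group, hydrolyse the enol ether and cyclodehydrate the δ-hydroxy-1,3-diketone to 15.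

Step 4. Catalyst turnover or enantiofacial selectivity may be poor with the enolisable aliphatic aldehyde, and the diene may hydrolyse or the aldehyde self-condense. The fallback sets out from 3 and returns at 8, replacing catalyst control by auxiliary control. A Nagao acetate aldol of 3 with (4S)-3-acetyl-4-isopropyl-1,3-thiazolidine-2-thione (Sn(OTf)2, N-ethylpiperidine, CH2Cl2, −78 °C; the auxiliary enantiomer is chosen to give the 3S adduct) would give (3S)-5-[4-(benzyloxy)-3-methoxyphenyl]-3-hydroxy-1-[(4S)-4-isopropyl-2-thioxo-1,3-thiazolidin-3-yl]pentan-1-one F4, from which the minor diastereomer is removable by chromatography. Displacement of the auxiliary with potassium methyl malonate (MgCl2, imidazole, THF) would give methyl (5S)-7-[4-(benzyloxy)-3-methoxyphenyl]-5-hydroxy-3-oxoheptanoate F5. Lactonisation (K2CO3, MeOH) would give (6S)-6-{2-[4-(benzyloxy)-3-methoxyphenyl]ethyl}dihydro-2H-pyran-2,4(3H)-dione F6. O-Methylation (Me2SO4, K2CO3, acetone) would then give 8.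

Step 8. The benzylic C2–O1 bond may be cleaved under the hydrogenolysis conditions needed to remove three benzyl groups, or saturation of the electron-rich vinylogous ester may be slow or facially unselective on the metal surface. The fallback sets out from 15 and returns at 17, separating the stereoselective reduction from the deprotection and avoiding hydrogen gas. Conjugate reduction of 15 with L-Selectride (THF, −78 °C; axial hydride delivery to C2, then protonation) should give the cis ketone (2S,6S)-2-[3,4-bis(benzyloxy)-5-methoxyphenyl]-6-{2-[4-(benzyloxy)-3-methoxyphenyl]ethyl}tetrahydro-4H-pyran-4-one F7. NaBH4 (MeOH, −20 °C) should give the all-cis alcohol (2S,4R,6S)-2-[3,4-bis(benzyloxy)-5-methoxyphenyl]-6-{2-[4-(benzyloxy)-3-methoxyphenyl]ethyl}tetrahydro-2H-pyran-4-ol F8. BCl3 with pentamethylbenzene (CH2Cl2, −78 °C) would then remove the three benzyl groups to give 17.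

**Further compounds**

F1 | step 7 | (2E,5S)-7-[4-(benzyloxy)-3-methoxyphenyl]-5-hydroxy-N,3-dimethoxy-N-methylhept-2-enamide | COc1cc(CC[C@H](O)C/C(OC)=C\C(=O)N(C)OC)ccc1OCc1ccccc1
F2 | step 7 | (2E,5S)-7-[4-(benzyloxy)-3-methoxyphenyl]-5-[(tert-butyldimethylsilyl)oxy]-N,3-dimethoxy-N-methylhept-2-enamide | COc1cc(CC[C@H](O[Si](C)(C)C(C)(C)C)C/C(OC)=C\C(=O)N(C)OC)ccc1OCc1ccccc1
F3 | step 7 | (2E,5S)-1-[3,4-bis(benzyloxy)-5-methoxyphenyl]-7-[4-(benzyloxy)-3-methoxyphenyl]-5-[(tert-butyldimethylsilyl)oxy]-3-methoxyhept-2-en-1-one | COc1cc(CC[C@H](O[Si](C)(C)C(C)(C)C)C/C(OC)=C\C(=O)c2cc(OCc3ccccc3)c(OCc3ccccc3)c(OC)c2)ccc1OCc1ccccc1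
F4 | step 4 | (3S)-5-[4-(benzyloxy)-3-methoxyphenyl]-3-hydroxy-1-[(4S)-4-isopropyl-2-thioxo-1,3-thiazolidin-3-yl]pentan-1-one | CC(C)[C@H]1CSC(=S)N1C(=O)C[C@@H](O)CCc1ccc(OCc2ccccc2)c(OC)c1
F5 | step 4 | methyl (5S)-7-[4-(benzyloxy)-3-methoxyphenyl]-5-hydroxy-3-oxoheptanoate | COC(=O)CC(=O)C[C@@H](O)CCc1ccc(OCc2ccccc2)c(OC)c1
F6 | step 4 | (6S)-6-{2-[4-(benzyloxy)-3-methoxyphenyl]ethyl}dihydro-2H-pyran-2,4(3H)-dione | COc1cc(CC[C@H]2CC(=O)CC(=O)O2)ccc1OCc1ccccc1
F7 | step 8 | (2S,6S)-2-[3,4-bis(benzyloxy)-5-methoxyphenyl]-6-{2-[4-(benzyloxy)-3-methoxyphenyl]ethyl}tetrahydro-4H-pyran-4-one | COc1cc(CC[C@H]2CC(=O)C[C@@H](c3cc(OCc4ccccc4)c(OCc4ccccc4)c(OC)c3)O2)ccc1OCc1ccccc1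
F8 | step 8 | (2S,4R,6S)-2-[3,4-bis(benzyloxy)-5-methoxyphenyl]-6-{2-[4-(benzyloxy)-3-methoxyphenyl]ethyl}tetrahydro-2H-pyran-4-ol | COc1cc(CC[C@H]2C[C@@H](O)C[C@@H](c3cc(OCc4ccccc4)c(OCc4ccccc4)c(OC)c3)O2)ccc1OCc1ccccc1
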